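**Assumption:** the SMILES has no stereocentre and no E/Z-stereogenic alkene (both alkenes end in CMe2). The aryl–(benzofuran-2-yl) axis is not expected to be configurationally stable. The target is therefore treated as achiral and no stereocontrol is needed.

## Retrosynthetic overview

1. The free 3'-OH comes from the C2-symmetric 3',5'-dimethyl ether by a final thiolate mono-O-demethylation, which avoids acid in the presence of the prenyl groups.
2. The furan ring is the only ring formed. It is made late by Sonogashira coupling and 5-endo-dig cyclisation of 4-iodoresorcinol with a hindered aryl acetylene, so no hindered biaryl coupling is needed.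
3. The aryl acetylene comes from the benzaldehyde by C1 homologation (Ohira–Bestmann).
4. Both prenyl groups come from a double Stille coupling on 2,6-dibromo-3,5-dimethoxybenzaldehyde.
5. The dibromide comes from regioselective dibromination of 3,5-dimethoxybenzaldehyde.

## Route

**Step 1**
Reactants: 1 3,5-dimethoxybenzaldehyde
Product: 2 2,6-dibromo-3,5-dimethoxybenzaldehyde
Conditions: Br2 (2.2 equiv), AcOH, 0 °C → rt
Reagents that add atoms: bromine, BrBr
Why: In this electrophilic aromatic bromination each OMe directs para/ortho to C2 and C6, while C4 between the two OMe groups is the most crowded site and the ring is deactivated after two bromines.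

**Step 2**
Reactants: 2 2,6-dibromo-3,5-dimethoxybenzaldehyde; 3 tributyl(3-methylbut-2-en-1-yl)stannane
Product: 4 3,5-dimethoxy-2,6-bis(3-methylbut-2-en-1-yl)benzaldehyde
Conditions: 3 (2.6 equiv), Pd(PPh3)4 (10 mol %), degassed DMF, 100 °C
Reagents that add atoms: tributyl(3-methylbut-2-en-1-yl)stannane, CCCC[Sn](CCCC)(CCCC)CC=C(C)C
Why: In this double Stille coupling the ortho-formyl group activates both C–Br bonds for oxidative addition, and reductive elimination from the less hindered terminus of the allyl-palladium species gives the linear prenyl group.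

**Step 3**
Reactants: 4 3,5-dimethoxy-2,6-bis(3-methylbut-2-en-1-yl)benzaldehyde; 5 dimethyl (1-diazo-2-oxopropyl)phosphonate
Product: 6 3-ethynyl-1,5-dimethoxy-2,4-bis(3-methylbut-2-en-1-yl)benzene
Conditions: 5 (1.5 equiv), K2CO3 (2 equiv), MeOH, rt
Reagents that add atoms: dimethyl (1-diazo-2-oxopropyl)phosphonate (Ohira–Bestmann reagent), COP(=O)(OC)C(=[N+]=[N-])C(C)=O
Why: This Ohira–Bestmann (Seyferth–Gilbert) homologation turns a non-enolisable aryl aldehyde into the terminal alkyne under mild base that leaves the prenyl groups and methyl ethers untouched.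

**Step 4**
Reactants: 6 3-ethynyl-1,5-dimethoxy-2,4-bis(3-methylbut-2-en-1-yl)benzene; 7 4-iodobenzene-1,3-diol (4-iodoresorcinol)
Product: 9 2-[3,5-dimethoxy-2,6-bis(3-methylbut-2-en-1-yl)phenyl]-1-benzofuran-6-ol, via alkynylresorcinol 8 (not isolated)
Conditions: PdCl2(PPh3)2 (5 mol %), CuI (10 mol %), Et3N, DMF, Ar, rt → 80 °C
Reagents that add atoms: 4-iodobenzene-1,3-diol, Oc1ccc(I)c(O)c1
Why: Sonogashira coupling takes place at the unhindered alkyne terminus, and the ortho-OH then adds across the metal-activated triple bond (5-endo-dig heteroannulation), which leaves the para-OH as the 6-hydroxyl.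

**Step 5**
Reactants: 9 2-[3,5-dimethoxy-2,6-bis(3-methylbut-2-en-1-yl)phenyl]-1-benzofuran-6-ol
Product: 10 2-[3-hydroxy-5-methoxy-2,6-bis(3-methylbut-2-en-1-yl)phenyl]-1-benzofuran-6-ol (target, CNP0324103.0)
Conditions: NaSEt (5 equiv), DMF, 130 °C; then cold 1 M HCl to pH 5
Reagents that add atoms: none
Why: This is an SN2 O-demethylation by thiolate in which the two OMe groups are equivalent, the first phenoxide deactivates the ring towards a second cleavage, and the basic medium avoids prenyl-to-chroman cyclisation.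

## Compound list

| No. | Name | SMILES | Role |
|---|---|---|---|
| 1 | 3,5-dimethoxybenzaldehyde | COc1cc(C=O)cc(OC)c1 | starting material |
| 2 | 2,6-dibromo-3,5-dimethoxybenzaldehyde | COc1cc(OC)c(Br)c(C=O)c1Br | intermediate |
| 3 | tributyl(3-methylbut-2-en-1-yl)stannane | CCCC[Sn](CCCC)(CCCC)CC=C(C)C | starting material |
| 4 | 3,5-dimethoxy-2,6-bis(3-methylbut-2-en-1-yl)benzaldehyde | COc1cc(OC)c(CC=C(C)C)c(C=O)c1CC=C(C)C | intermediate |
| 5 | dimethyl (1-diazo-2-oxopropyl)phosphonate | COP(=O)(OC)C(=[N+]=[N-])C(C)=O | starting material |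
| 6 | 3-ethynyl-1,5-dimethoxy-2,4-bis(3-methylbut-2-en-1-yl)benzene | COc1cc(OC)c(CC=C(C)C)c(C#C)c1CC=C(C)C | intermediate |
| 7 | 4-iodobenzene-1,3-diol | Oc1ccc(I)c(O)c1 | starting material |
| 8 | 4-{[3,5-dimethoxy-2,6-bis(3-methylbut-2-en-1-yl)phenyl]ethynyl}benzene-1,3-diol | COc1cc(OC)c(CC=C(C)C)c(C#Cc2ccc(O)cc2O)c1CC=C(C)C | intermediate (not isolated) |
| 9 | 2-[3,5-dimethoxy-2,6-bis(3-methylbut-2-en-1-yl)phenyl]-1-benzofuran-6-ol | COc1cc(OC)c(CC=C(C)C)c(-c2cc3ccc(O)cc3o2)c1CC=C(C)C | intermediate |
| 10 | 2-[3-hydroxy-5-methoxy-2,6-bis(3-methylbut-2-en-1-yl)phenyl]-1-benzofuran-6-ol | COc1cc(O)c(CC=C(C)C)c(-c2cc3ccc(O)cc3o2)c1CC=C(C)C | target |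

**Total step count:** 5
**Longest linear sequence:** 5 (1 → 2 → 4 → 6 → 9 → 10)

## Steps most likely to fail, with fallbacks

**Step 2 (double Stille prenylation).** The risks are γ-coupling to the reverse-prenyl isomer, stalling after the first coupling, and allylstannane addition to the aldehyde.
The fallback sets out from 2. It installs two plain allyl groups, which have no regiochemical ambiguity, using allyltributylstannane and Pd(PPh3)4 in toluene at 110 °C. This gives 2,6-diallyl-3,5-dimethoxybenzaldehyde F1.
Double olefin cross-metathesis of F1 with excess 2-methylbut-2-ene (Grubbs II, CH2Cl2, 40 °C) then converts both allyl groups to prenyl groups. The fallback comes back to the route at 4.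

**Step 4 (tandem Sonogashira/heteroannulation with unprotected 4-iodoresorcinol).** The risks are the air-sensitive, electron-rich iodide, Glaser dimerisation of 6, and slow ring closure next to the bulky aryl group.
The fallback sets out from 7, with 6 as the coupling partner, and separates the two events.
- Acetylation of 7 (Ac2O, pyridine) gives 4-iodo-1,3-phenylene diacetate F2.
- F2 is a more reactive and more stable Sonogashira partner for 6 (PdCl2(PPh3)2, CuI, Et3N, THF, rt). The coupling gives 4-{[3,5-dimethoxy-2,6-bis(3-methylbut-2-en-1-yl)phenyl]ethynyl}-1,3-phenylene diacetate F3.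
- Treating F3 with Cs2CO3 in MeOH/DMF at 70 °C removes both acetates and closes the furan by base-mediated 5-endo-dig attack of the phenoxide, passing through 8.

The fallback comes back to the route at 9.

**Step 5 (late mono-demethylation).** The risks are incomplete conversion, over-cleavage to the resorcinol, and decomposition at 130 °C.
The fallback sets out from 2 and differentiates the two oxygens before any acid-sensitive prenyl group is present.
- BBr3 (1.0 equiv, CH2Cl2, −78 → 0 °C) gives 2,6-dibromo-3-hydroxy-5-methoxybenzaldehyde F4.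
- Double Stille coupling of F4 with 3 gives 3-hydroxy-5-methoxy-2,6-bis(3-methylbut-2-en-1-yl)benzaldehyde F5.
- Ohira–Bestmann homologation of F5 with 5 gives 3-ethynyl-5-methoxy-2,4-bis(3-methylbut-2-en-1-yl)phenol F6.
- Sonogashira coupling of F6 with 7 gives 4-{[3-hydroxy-5-methoxy-2,6-bis(3-methylbut-2-en-1-yl)phenyl]ethynyl}benzene-1,3-diol F7, which cyclises in the same flask. Only the resorcinol ortho-OH can reach the alkyne.

The fallback comes back to the route at 10.

## Further compounds

F1 | step 2 | 2,6-diallyl-3,5-dimethoxybenzaldehyde | COc1cc(OC)c(CC=C)c(C=O)c1CC=C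
F2 | step 4 | 4-iodo-1,3-phenylene diacetate | CC(=O)Oc1ccc(I)c(OC(C)=O)c1
F3 | step 4 | 4-{[3,5-dimethoxy-2,6-bis(3-methylbut-2-en-1-yl)phenyl]ethynyl}-1,3-phenylene diacetate | COc1cc(OC)c(CC=C(C)C)c(C#Cc2ccc(OC(C)=O)cc2OC(C)=O)c1CC=C(C)C
F4 | step 5 | 2,6-dibromo-3-hydroxy-5-methoxybenzaldehyde | COc1cc(O)c(Br)c(C=O)c1Br
F5 | step 5 | 3-hydroxy-5-methoxy-2,6-bis(3-methylbut-2-en-1-yl)benzaldehyde | COc1cc(O)c(CC=C(C)C)c(C=O)c1CC=C(C)C
F6 | step 5 | 3-ethynyl-5-methoxy-2,4-bis(3-methylbut-2-en-1-yl)phenol | COc1cc(O)c(CC=C(C)C)c(C#C)c1CC=C(C)C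
F7 | step 5 | 4-{[3-hydroxy-5-methoxy-2,6-bis(3-methylbut-2-en-1-yl)phenyl]ethynyl}benzene-1,3-diol | COc1cc(O)c(CC=C(C)C)c(C#Cc2ccc(O)cc2O)c1CC=C(C)C
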